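**Retrosynthetic overview**
- The route rests on the furan ring. C2 is bound to O1 and carries ring B, C3 carries the formyl carbon, and C3a sits on ring A between two oxygenated carbons (C7a–O1 and C4–OH). Cutting C2–C3 therefore leads back to a carbene at C3 and an O–CH2–(ring B) C–H bond, in a ring-A arylacetate that bears two identical ring-B benzyl ethers.
- Rings A and B are bought. The O-heterocycle is the only ring made: it closes at C2–C3 as a dihydrofuran in step 7 and is aromatized in step 8, where the same quinone also removes the unused benzyl ether from O4.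
- The C5 prenyl group is delivered from O4 (1,1-dimethylallyl ether, aromatic Claisen; C5 is the only open ortho carbon). The C3 ester is then taken down to CHO, and the ring-B MOM group is removed last.
- The diazo ester comes from 5-methoxyresorcinol by iodination between the hydroxyls, double Mitsunobu etherification, Negishi–Reformatsky coupling and diazo transfer.

Key step: step 7

Remark (assumption): the target has no stereocentre, so 13 is made as a racemate. Any trans isomer formed with it is carried on, because step 8 erases C2 and C3.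
Abbreviation: ArB = 2-methoxy-4-(methoxymethoxy)phenyl (ring B with its 4'-OH masked). Benzofuran numbering: O1, C2, C3, C3a, C4–C7, C7a.

Step 1
Reactants: 1 4-hydroxy-2-methoxybenzaldehyde
Product: 2 2-methoxy-4-(methoxymethoxy)benzaldehyde
Conditions: MOMCl, K2CO3, acetone, 0 °C → rt
Reagents that add atoms: chloromethyl methyl ether (MOMCl), COCCl
Why: Williamson-type O-alkylation of the acidic para-formyl phenoxide installs an acetal that tolerates every basic, reductive, oxidative and metal-catalysed step up to step 13.

Step 2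
Reactants: 2 2-methoxy-4-(methoxymethoxy)benzaldehyde
Product: 3 [2-methoxy-4-(methoxymethoxy)phenyl]methanol
Conditions: NaBH4, MeOH, 0 °C
Reagents that add atoms: none
Why: Borohydride reduction of the aldehyde gives the benzyl alcohol, which is used as such because a halide with this ortho/para donor pattern would self-condense on storage.

Step 3
Reactants: 4 5-methoxybenzene-1,3-diol (5-methoxyresorcinol)
Product: 5 2-iodo-5-methoxybenzene-1,3-diol
Conditions: I2 (1 equiv), NaHCO3, THF–H2O, 0 °C
Reagents that add atoms: iodine, II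
Why: In electrophilic aromatic iodination under bicarbonate buffer, resorcinols react through the phenoxide at the carbon between the two hydroxyls (here also para to OMe), which marks the future C3a.

Step 4
Reactants: 5 2-iodo-5-methoxybenzene-1,3-diol; 3 [2-methoxy-4-(methoxymethoxy)phenyl]methanol (2.2 equiv)
Product: 7 2-iodo-5-methoxy-1,3-bis(ArB-methoxy)benzene, via monoether 6 (not isolated)
Conditions: PPh3, DIAD, THF, 0 °C → rt
Reagents that add atoms: none
Why: Double Mitsunobu etherification, well established for 2-iodoresorcinols, alkylates both phenols under neutral conditions with the primary benzylic alcohol and leaves the MOM groups and the C–I bond untouched.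

Step 5
Reactants: 7 2-iodo-5-methoxy-1,3-bis(ArB-methoxy)benzene; 8 methyl bromoacetate
Product: 10 methyl [4-methoxy-2,6-bis(ArB-methoxy)phenyl]acetate, via zinc reagent 9 (not isolated)
Conditions: Zn dust, TMSCl (cat.), THF, 40 °C (8 → 9); then 7, Pd2(dba)3 (2.5 mol %), XPhos (10 mol %), THF, 60 °C
Reagents that add atoms: none
Why: This Negishi-type coupling of a Reformatsky reagent runs by oxidative addition of zerovalent palladium into Ar–I, transmetalation and reductive elimination, with the bulky biaryl phosphine coping with the two ortho alkoxy groups and the base-free medium sparing the benzyl ethers.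

Step 6
Reactants: 10 methyl [4-methoxy-2,6-bis(ArB-methoxy)phenyl]acetate
Product: 11 methyl diazo[4-methoxy-2,6-bis(ArB-methoxy)phenyl]acetate
Conditions: p-ABSA (1.5 equiv), DBU (2 equiv), MeCN, 0 °C → rt, dark; chromatography on Et3N-washed silica
Reagents that add atoms: 4-acetamidobenzenesulfonyl azide (p-ABSA), CC(=O)Nc1ccc(cc1)S(=O)(=O)N=[N+]=[N-]
Why: In this Regitz diazo transfer the benzylic ester enolate adds to the terminal azide nitrogen and the triazene collapses to the aryldiazoacetate and the sulfonamide.

Step 7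
Reactants: 11 methyl diazo[4-methoxy-2,6-bis(ArB-methoxy)phenyl]acetate
Product: 13 racemic methyl cis-(2R,3S)-6-methoxy-2-ArB-4-(ArB-methoxy)-2,3-dihydro-1-benzofuran-3-carboxylate, via rhodium carbene 12 (not isolated)
Conditions: Rh2(OAc)4 (1 mol %), 4 Å MS, CH2Cl2, slow addition of 11, 0 °C → rt
Reagents that add atoms: none
Why: Rh2(OAc)4 binds the nucleophilic diazo carbon of 11 and nitrogen leaves, giving the donor–acceptor carbene 12 on the divalent rhodium dimer, tamed by the trialkoxyaryl donor and therefore selective. The carbene carbon (future C3) then inserts, in one concerted but asynchronous event with strong hydride-transfer character, into an O–CH2–ArB C–H bond (future C2), which is the known intramolecular 1,5 C–H insertion of aryldiazoacetates into ortho-benzyloxy groups. The dihydrofuran ring (C3, C3a, C7a, O1, C2) closes by C–C bond formation through a five-membered transition state, whereas ylide formation at the ether oxygen would need a four-membered ring and every other sp3 C–H would need a ring of four or of nine and more atoms. C2 and C3 are set together: the hydrogen ends on C3 with retention at C2, and ring B turns away from the carboxylate wall of the catalyst, which should favour the cis isomer kinetically, as a racemate because catalyst and substrate are achiral. The step needs chemoselectivity over carbene dimerisation, O–H insertion into water and attack on ring B, and this is secured by slow addition, molecular sieves and a C–H bond activated twice (by the ether oxygen and by the ortho/para-dialkoxyaryl group), while site selectivity is no issue because the two benzyl ethers of 11 are equivalent by symmetry. The relative configuration has no consequence, since step 8 removes both centres.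

Step 8
Reactants: 13 racemic methyl cis-6-methoxy-2-ArB-4-(ArB-methoxy)-2,3-dihydro-1-benzofuran-3-carboxylate
Product: 15 methyl 4-hydroxy-6-methoxy-2-ArB-1-benzofuran-3-carboxylate, via dihydrobenzofuranol 14 (not isolated)
Conditions: DDQ (1.2 equiv), 1,4-dioxane–H2O (20:1), rt; then DDQ (1.5 equiv), 70 °C
Reagents that add atoms: none
Why: DDQ should first abstract hydride from the unhindered dialkoxybenzyl CH2 (oxidative benzyl ether cleavage through the oxocarbenium ion and its hemiacetal) and then, on warming, from C2–H, whose cation is stabilised by O1 and ring B and loses the acidic C3–H, a quinone dehydrogenation that aromatizes the furan.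

Step 9
Reactants: 15 methyl 4-hydroxy-6-methoxy-2-ArB-1-benzofuran-3-carboxylate; 16 3-chloro-3-methylbut-1-yne
Product: 17 methyl 6-methoxy-2-ArB-4-[(2-methylbut-3-yn-2-yl)oxy]-1-benzofuran-3-carboxylate
Conditions: CuCl2·2H2O (1 mol %), DBU (1.5 equiv), MeCN, 0 °C → rt
Reagents that add atoms: none
Why: Copper-catalysed propargylic etherification lets the phenoxide at O4, the only free OH, bond to the tertiary carbon through a copper acetylide-derived electrophile, which is not possible by plain SN2.

Step 10
Reactants: 17 methyl 6-methoxy-2-ArB-4-[(2-methylbut-3-yn-2-yl)oxy]-1-benzofuran-3-carboxylate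
Product: 18 methyl 6-methoxy-2-ArB-4-[(2-methylbut-3-en-2-yl)oxy]-1-benzofuran-3-carboxylate
Conditions: H2 (1 atm), Pd/CaCO3 poisoned with Pb(OAc)2 (Lindlar catalyst), quinoline, EtOAc, rt
Reagents that add atoms: none
Why: Lindlar semihydrogenation stops at the terminal alkene and leaves the tetrasubstituted, ester-bearing furan double bond alone.

Step 11
Reactants: 18 methyl 6-methoxy-2-ArB-4-[(2-methylbut-3-en-2-yl)oxy]-1-benzofuran-3-carboxylate
Product: 20 methyl 4-hydroxy-6-methoxy-2-ArB-5-(3-methylbut-2-en-1-yl)-1-benzofuran-3-carboxylate, via cyclohexadienone 19 (not isolated)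
Conditions: PhNEt2, 130 °C
Reagents that add atoms: none
Why: The aromatic Claisen rearrangement can only end productively at C5, because the other ortho carbon (C3a) is a ring-fusion atom; the [3,3] shift inverts the 1,1-dimethylallyl unit into prenyl, dienone 19 tautomerises to the phenol, and the basic solvent suppresses ionisation of the tertiary ether.

Step 12
Reactants: 20 methyl 4-hydroxy-6-methoxy-2-ArB-5-(3-methylbut-2-en-1-yl)-1-benzofuran-3-carboxylate
Product: 21 3-(hydroxymethyl)-6-methoxy-2-ArB-5-(3-methylbut-2-en-1-yl)-1-benzofuran-4-ol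
Conditions: i-Bu2AlH (4 equiv), CH2Cl2, −78 → 0 °C; aq. potassium sodium tartrate; crude product used at once
Reagents that add atoms: none
Why: In this hydride reduction of the ester, the first equivalent of i-Bu2AlH is spent on the phenol, the prenyl alkene and the MOM ether are inert at this temperature, and the neutral work-up protects the ionisable carbinol.

Step 13
Reactants: 21 3-(hydroxymethyl)-6-methoxy-2-ArB-5-(3-methylbut-2-en-1-yl)-1-benzofuran-4-ol
Product: 22 4-hydroxy-6-methoxy-2-ArB-5-(3-methylbut-2-en-1-yl)-1-benzofuran-3-carbaldehyde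
Conditions: activated MnO2 (excess), CH2Cl2, rt
Reagents that add atoms: none
Why: MnO2 oxidation is selective for the activated heteroaryl carbinol and stops at the aldehyde, which is then stabilised by a hydrogen bond from the C4 hydroxyl.

Step 14
Reactants: 22 4-hydroxy-6-methoxy-2-ArB-5-(3-methylbut-2-en-1-yl)-1-benzofuran-3-carbaldehyde
Product: 23 4-hydroxy-2-(4-hydroxy-2-methoxyphenyl)-6-methoxy-5-(3-methylbut-2-en-1-yl)-1-benzofuran-3-carbaldehyde (the target)
Conditions: 3 M aq. HCl, MeOH, rt, stopped at full conversion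
Reagents that add atoms: none
Why: Acid-catalysed acetal exchange removes the aryl MOM ether under the mild conditions usual for ortho-prenylphenols, and the C4 hydroxyl, tied up by the formyl group, is a poor nucleophile for chroman formation.

**Compound list**
1 | 4-hydroxy-2-methoxybenzaldehyde | O=Cc1ccc(O)cc1OC | starting material
2 | 2-methoxy-4-(methoxymethoxy)benzaldehyde | O=Cc1ccc(OCOC)cc1OC | intermediate
3 | [2-methoxy-4-(methoxymethoxy)phenyl]methanol | OCc1ccc(OCOC)cc1OC | intermediate
4 | 5-methoxybenzene-1,3-diol | COc1cc(O)cc(O)c1 | starting material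
5 | 2-iodo-5-methoxybenzene-1,3-diol | COc1cc(O)c(I)c(O)c1 | intermediate
6 | 2-iodo-5-methoxy-3-{[2-methoxy-4-(methoxymethoxy)phenyl]methoxy}phenol (not isolated) | COc1cc(O)c(I)c(OCc2ccc(OCOC)cc2OC)c1 | intermediate
7 | 2-iodo-5-methoxy-1,3-bis{[2-methoxy-4-(methoxymethoxy)phenyl]methoxy}benzene | COc1cc(OCc2ccc(OCOC)cc2OC)c(I)c(OCc2ccc(OCOC)cc2OC)c1 | intermediate
8 | methyl bromoacetate | COC(=O)CBr | starting material
9 | (2-methoxy-2-oxoethyl)zinc bromide (not isolated) | COC(=O)C[Zn]Br | intermediate
10 | methyl (4-methoxy-2,6-bis{[2-methoxy-4-(methoxymethoxy)phenyl]methoxy}phenyl)acetate | COC(=O)Cc1c(OCc2ccc(OCOC)cc2OC)cc(OC)cc1OCc1ccc(OCOC)cc1OC | intermediate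
11 | methyl diazo(4-methoxy-2,6-bis{[2-methoxy-4-(methoxymethoxy)phenyl]methoxy}phenyl)acetate | COC(=O)C(=[N+]=[N-])c1c(OCc2ccc(OCOC)cc2OC)cc(OC)cc1OCc1ccc(OCOC)cc1OC | intermediate
12 | rhodium carbene from 11, with the Rh2(OAc)4 unit written as [Rh] (not isolated) | COC(=O)C(=[Rh])c1c(OCc2ccc(OCOC)cc2OC)cc(OC)cc1OCc1ccc(OCOC)cc1OC | intermediate
13 | racemic methyl cis-(2R,3S)-6-methoxy-2-[2-methoxy-4-(methoxymethoxy)phenyl]-4-{[2-methoxy-4-(methoxymethoxy)phenyl]methoxy}-2,3-dihydro-1-benzofuran-3-carboxylate (relative configuration drawn) | COC(=O)[C@@H]1[C@H](c2ccc(OCOC)cc2OC)Oc2cc(OC)cc(OCc3ccc(OCOC)cc3OC)c12 | intermediate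
14 | racemic methyl cis-4-hydroxy-6-methoxy-2-[2-methoxy-4-(methoxymethoxy)phenyl]-2,3-dihydro-1-benzofuran-3-carboxylate (not isolated) | COC(=O)[C@@H]1[C@H](c2ccc(OCOC)cc2OC)Oc2cc(OC)cc(O)c12 | intermediate
15 | methyl 4-hydroxy-6-methoxy-2-[2-methoxy-4-(methoxymethoxy)phenyl]-1-benzofuran-3-carboxylate | COC(=O)c1c(-c2ccc(OCOC)cc2OC)oc2cc(OC)cc(O)c12 | intermediate
16 | 3-chloro-3-methylbut-1-yne | CC(C)(Cl)C#C | starting material
17 | methyl 6-methoxy-2-[2-methoxy-4-(methoxymethoxy)phenyl]-4-[(2-methylbut-3-yn-2-yl)oxy]-1-benzofuran-3-carboxylate | COC(=O)c1c(-c2ccc(OCOC)cc2OC)oc2cc(OC)cc(OC(C)(C)C#C)c12 | intermediate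
18 | methyl 6-methoxy-2-[2-methoxy-4-(methoxymethoxy)phenyl]-4-[(2-methylbut-3-en-2-yl)oxy]-1-benzofuran-3-carboxylate | COC(=O)c1c(-c2ccc(OCOC)cc2OC)oc2cc(OC)cc(OC(C)(C)C=C)c12 | intermediate
19 | racemic methyl 6-methoxy-2-[2-methoxy-4-(methoxymethoxy)phenyl]-5-(3-methylbut-2-en-1-yl)-4-oxo-4,5-dihydro-1-benzofuran-3-carboxylate (not isolated) | COC(=O)c1c(-c2ccc(OCOC)cc2OC)oc2C=C(OC)C(CC=C(C)C)C(=O)c12 | intermediate
20 | methyl 4-hydroxy-6-methoxy-2-[2-methoxy-4-(methoxymethoxy)phenyl]-5-(3-methylbut-2-en-1-yl)-1-benzofuran-3-carboxylate | COC(=O)c1c(-c2ccc(OCOC)cc2OC)oc2cc(OC)c(CC=C(C)C)c(O)c12 | intermediate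
21 | 3-(hydroxymethyl)-6-methoxy-2-[2-methoxy-4-(methoxymethoxy)phenyl]-5-(3-methylbut-2-en-1-yl)-1-benzofuran-4-ol | OCc1c(-c2ccc(OCOC)cc2OC)oc2cc(OC)c(CC=C(C)C)c(O)c12 | intermediate
22 | 4-hydroxy-6-methoxy-2-[2-methoxy-4-(methoxymethoxy)phenyl]-5-(3-methylbut-2-en-1-yl)-1-benzofuran-3-carbaldehyde | O=Cc1c(-c2ccc(OCOC)cc2OC)oc2cc(OC)c(CC=C(C)C)c(O)c12 | intermediate
23 | 4-hydroxy-2-(4-hydroxy-2-methoxyphenyl)-6-methoxy-5-(3-methylbut-2-en-1-yl)-1-benzofuran-3-carbaldehyde | COc1cc(O)ccc1-c1oc2cc(OC)c(CC=C(C)C)c(O)c2c1C=O | target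

**Total step count:** 14
**Longest linear sequence:** 13 steps (steps 1, 2 and 4–14, from 1). The ring-A branch from 4 is 12 steps.

**Steps most likely to fail**

1. Step 7 (C–H insertion).
   - Risk: the crowded, very electron-rich carbene may be lost to dimerisation or azine formation. It may attack ring B (cyclopropanation and ring expansion). The hydride transfer may also run ahead of C–C bond formation, so that the ion pair falls apart.
   - Fallback: C2–C3 is made by aldol chemistry and the ring is closed at O1–C2. It sets out from 10 and comes back at 15.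
   - The lithium enolate of 10 (LiN(SiMe3)2, THF, −78 °C) is added to aldehyde 2 to give the β-hydroxy ester F1 as a diastereomer mixture. Dess–Martin periodinane (NaHCO3, CH2Cl2) should oxidise it to the β-keto ester F2.
   - Hydrogenolysis (H2, Pd/C, EtOAc) takes off both benzyl ethers to give the bis-phenol keto ester F3. Either of its two equivalent phenols adds to the ketone and water is lost (PPTS, toluene, 60 °C) to give 15. Steps 6 to 8 are thus bypassed.

2. Step 8 (DDQ).
   - Risk: the liberated electron-rich phenol may be over-oxidised, or the dehydrogenation may stall after the ether cleavage.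
   - Fallback: anionic selenation with syn elimination, then reductive debenzylation. It sets out from 13 and comes back at 15.
   - Deprotonation at C3 (LiN(SiMe3)2, THF, −78 °C) and trapping with PhSeBr on the face away from ring B gives the 3-phenylselanyl ester F4. Oxidation (H2O2, CH2Cl2, 0 °C) and syn elimination of the selenoxide toward C2–H gives the benzofuran benzyl ether F5.
   - Hydrogenolysis (H2, Pd/C, EtOAc) then frees O4 and gives 15. It is safe at this stage because C2–O1 is no longer an sp3 benzylic bond.

3. Step 6 (diazo transfer).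
   - Risk: the hindered, electron-rich arylacetate may be deprotonated too slowly by DBU, so that the transfer stalls and the sulfonyl azide decays.
   - Fallback: the diazo group is made from a ketone instead of an enolate. It sets out from 7 and comes back at 11, and it also bypasses step 5.
   - Iodine–lithium exchange (n-BuLi, THF, −78 °C) and inverse addition to excess dimethyl oxalate gives the aryl glyoxylate F6. Condensation with TsNHNH2 (MeOH, 50 °C) gives the tosylhydrazone F7. DBU (CH2Cl2, rt) then expels sulfinate in a Bamford–Stevens-type elimination to give 11.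

**Further compounds**
F1 | step 7 | methyl 3-hydroxy-3-[2-methoxy-4-(methoxymethoxy)phenyl]-2-(4-methoxy-2,6-bis{[2-methoxy-4-(methoxymethoxy)phenyl]methoxy}phenyl)propanoate (diastereomer mixture) | COC(=O)C(C(O)c1ccc(OCOC)cc1OC)c1c(OCc2ccc(OCOC)cc2OC)cc(OC)cc1OCc1ccc(OCOC)cc1OC
F2 | step 7 | methyl 3-[2-methoxy-4-(methoxymethoxy)phenyl]-2-(4-methoxy-2,6-bis{[2-methoxy-4-(methoxymethoxy)phenyl]methoxy}phenyl)-3-oxopropanoate (racemic) | COC(=O)C(C(=O)c1ccc(OCOC)cc1OC)c1c(OCc2ccc(OCOC)cc2OC)cc(OC)cc1OCc1ccc(OCOC)cc1OC
F3 | step 7 | methyl 2-(2,6-dihydroxy-4-methoxyphenyl)-3-[2-methoxy-4-(methoxymethoxy)phenyl]-3-oxopropanoate (racemic) | COC(=O)C(C(=O)c1ccc(OCOC)cc1OC)c1c(O)cc(OC)cc1O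
F4 | step 8 | racemic methyl 6-methoxy-2-[2-methoxy-4-(methoxymethoxy)phenyl]-4-{[2-methoxy-4-(methoxymethoxy)phenyl]methoxy}-3-(phenylselanyl)-2,3-dihydro-1-benzofuran-3-carboxylate, SePh trans to ring B | COC(=O)[C@]1([Se]c3ccccc3)[C@H](c2ccc(OCOC)cc2OC)Oc2cc(OC)cc(OCc3ccc(OCOC)cc3OC)c12
F5 | step 8 | methyl 6-methoxy-2-[2-methoxy-4-(methoxymethoxy)phenyl]-4-{[2-methoxy-4-(methoxymethoxy)phenyl]methoxy}-1-benzofuran-3-carboxylate | COC(=O)c1c(-c2ccc(OCOC)cc2OC)oc2cc(OC)cc(OCc3ccc(OCOC)cc3OC)c12
F6 | step 6 | methyl (4-methoxy-2,6-bis{[2-methoxy-4-(methoxymethoxy)phenyl]methoxy}phenyl)(oxo)acetate | COC(=O)C(=O)c1c(OCc2ccc(OCOC)cc2OC)cc(OC)cc1OCc1ccc(OCOC)cc1OC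
F7 | step 6 | methyl (4-methoxy-2,6-bis{[2-methoxy-4-(methoxymethoxy)phenyl]methoxy}phenyl)[2-(4-methylbenzenesulfonyl)hydrazinylidene]acetate | COC(=O)C(=NNS(=O)(=O)c1ccc(C)cc1)c1c(OCc2ccc(OCOC)cc2OC)cc(OC)cc1OCc1ccc(OCOC)cc1OC
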